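**Retrosynthetic overview**
- The strategy rests on ring B: a resorcinol monoether (free OH at C4', OMe at C2') whose C5', ortho to the free OH, carries the quaternary carbon CMe2–CH=CH2. Ring B is therefore built around that carbon, not substituted afterwards.
- Target 28 ⇒ removal of three MOM ethers from flavanone 27 ⇒ C2–C1' bond by rhodium-catalysed asymmetric 1,4-addition of arylboronic acid 21 to chromone 26 (sets the only stereocentre, 2S).
- Ring B ⇒ Danheiser benzannulation of dienyl diazoketone 8 with methoxyacetylene 11, forming C1'–C6', C1'–C2', C3'–C4' and C4'–C5'; C1' is then functionalised via Br and B(OH)2.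
- Diazoketone 8 ⇒ prenyl Grignard reagent plus formaldehyde (quaternary carbon made at the aliphatic stage), oxidation, Horner–Wadsworth–Emmons olefination, diazo transfer. Chromone 26 ⇒ 2,4,6-trihydroxyacetophenone by C-prenylation, selective bis-MOM protection and enaminone cyclisation.
- Ring order: ring A is bought, ring B is built in step 6, the pyranone ring C is closed in step 12 and saturated at C2 in step 13.

Key step: step 6

Assumption: the sense of induction of the chiral diene–rhodium catalyst on the chromone is taken to parallel that on cyclohexenone, so the (1S,4S) ligand is proposed for aryl delivery to the Re face of C2; if a first run shows the opposite sense, the (1R,4R) ligand is used.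

**Route**

Step 1
Reactants: 1 prenyl chloride (1-chloro-3-methylbut-2-ene)
Product: 3 2,2-dimethylbut-3-en-1-ol, via prenylmagnesium chloride 2 (not isolated)
Conditions: Mg, THF, 0 °C (slow addition); (CH2O)n, 0 °C to rt; aq. NH4Cl
Reagents that add atoms: formaldehyde (as paraformaldehyde), C=O
Why: Allylic Grignard addition with allylic transposition (SE2' through a six-membered transition state) joins the tertiary γ-carbon of the prenyl reagent to formaldehyde and so creates the quaternary carbon at the aliphatic stage.

Step 2
Reactants: 3 2,2-dimethylbut-3-en-1-ol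
Product: 4 2,2-dimethylbut-3-enal
Conditions: TEMPO (cat.), PhI(OAc)2, CH2Cl2, rt; washed and carried on as a CH2Cl2 solution
Reagents that add atoms: none
Why: TEMPO-catalysed oxidation with PhI(OAc)2 stops at the aldehyde, which has no α-hydrogen and so can neither enolise nor move its double bond into conjugation.

Step 3
Reactants: 4 2,2-dimethylbut-3-enal; 5 dimethyl (2-oxopropyl)phosphonate
Product: 6 (E)-5,5-dimethylhepta-3,6-dien-2-one
Conditions: LiCl, i-Pr2NEt, MeCN, rt
Reagents that add atoms: none
Why: Horner–Wadsworth–Emmons olefination under Masamune–Roush conditions should give the (E)-enone, the non-enolisable hindered aldehyde reacting cleanly with the stabilised ketophosphonate anion.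

Step 4
Reactants: 6 (E)-5,5-dimethylhepta-3,6-dien-2-one
Product: 8 (E)-1-diazo-5,5-dimethylhepta-3,6-dien-2-one, via trifluoroacetyl ketone 7 (not isolated)
Conditions: LiN(SiMe3)2, THF, −78 °C; CF3CO2CH2CF3; 5% aq. HCl work-up; then MsN3, Et3N, H2O, MeCN, rt
Reagents that add atoms: methanesulfonyl azide, CS(=O)(=O)N=[N+]=[N-]
Why: Detrifluoroacetylative diazo transfer (Danheiser modification of the Regitz reaction): the lithium enolate can form only at the methyl group because the γ-carbon is quaternary, and the trifluoroacetylated diketone accepts the diazo group with loss of the trifluoroacetyl unit as its N-sulfonyl amide.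

Step 5
Reactants: 9 chloroacetaldehyde dimethyl acetal (2-chloro-1,1-dimethoxyethane)
Product: 11 methoxyacetylene, via sodium methoxyacetylide 10 (not isolated)
Conditions: NaNH2 (3 equiv), liq. NH3, −33 °C; then cold aq. NaCl, −70 °C; distilled into cold ClCH2CH2Cl
Reagents that add atoms: none
Why: Twofold base-induced elimination (HCl, then methanol) with NaNH2 in liquid ammonia is the standard preparation of alkoxyacetylenes from haloacetals and gives the acetylide, which is protonated on quench; the low-boiling ynol ether is kept as a cold titrated solution.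

Step 6
Reactants: 8 (E)-1-diazo-5,5-dimethylhepta-3,6-dien-2-one; 11 methoxyacetylene
Product: 16 5-methoxy-2-(2-methylbut-3-en-2-yl)phenol, via vinylketene 12 (not isolated), via vinylcyclobutenone 13 (not isolated), via dienylketene 14 (not isolated), via cyclohexadienone 15 (not isolated)
Conditions: 11 (3 equiv), hν (365 nm), ClCH2CH2Cl, 5 °C, sealed Pyrex tube; then 80 °C, dark
Reagents that add atoms: none
Why: Light expels N2 from 8 and the alkenyl group shifts to the diazo carbon (Wolff rearrangement, forming C1'–C6') to give vinylketene 12, whose ketene C=C adds the ynol ether in a [2+2] cycloaddition (ketene carbonyl carbon to the unsubstituted alkyne carbon, C3'–C4'; ketene α-carbon to the methoxy-bearing carbon, C1'–C2') to give cyclobutenone 13. Reversible 4π electrocyclic opening of 13 gives dienylketene 14, and ring B is closed by a disrotatory 6π electrocyclisation (forming C4'–C5') to dienone 15, which tautomerises to phenol 16. The closest known reaction is the diazoketone variant of the Danheiser benzannulation with alkoxy- and silyloxyacetylenes. No stereocentre is formed. The step needs regiocontrol in the [2+2] event, which the polarity of the partners secures: the nucleophilic β-carbon of the ynol ether bonds to the electrophilic ketene carbon, so OMe ends meta to the new OH and para to the quaternary substituent. It also needs the skipped diene to stay a spectator, which the quaternary carbon secures (no conjugation, no γ-hydrogen), helped by irradiating only where the diazoketone absorbs and running the electrocyclic steps thermally in the dark.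

Step 7
Reactants: 16 5-methoxy-2-(2-methylbut-3-en-2-yl)phenol
Product: 17 4-methoxy-2-(methoxymethoxy)-1-(2-methylbut-3-en-2-yl)benzene
Conditions: NaH, MOMCl, THF/DMF, 0 °C to rt
Reagents that add atoms: chloromethyl methyl ether, COCCl
Why: Williamson etherification of the sodium phenoxide masks the hydroxyl before bromination, so that the electrophile cannot trigger bromoetherification of the neighbouring vinyl group by the free phenol.

Step 8
Reactants: 17 4-methoxy-2-(methoxymethoxy)-1-(2-methylbut-3-en-2-yl)benzene
Product: 18 1-bromo-2-methoxy-4-(methoxymethoxy)-5-(2-methylbut-3-en-2-yl)benzene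
Conditions: NBS, MeCN, 0 °C, dark
Reagents that add atoms: N-bromosuccinimide, O=C1CCC(=O)N1Br
Why: Electrophilic aromatic bromination should go to C1' (para to OMOM, ortho to OMe), since the position para to OMe is occupied and C3' is flanked by two alkoxy groups, while the monosubstituted neopentyl-type alkene is far less nucleophilic than the dialkoxyarene.

Step 9
Reactants: 18 1-bromo-2-methoxy-4-(methoxymethoxy)-5-(2-methylbut-3-en-2-yl)benzene
Product: 21 [2-methoxy-4-(methoxymethoxy)-5-(2-methylbut-3-en-2-yl)phenyl]boronic acid, via aryllithium 19 (not isolated), via lithium triisopropoxyborate 20 (not isolated)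
Conditions: n-BuLi, THF, −78 °C; B(Oi-Pr)3, −78 to 0 °C; aq. NH4Cl
Reagents that add atoms: triisopropyl borate, CC(C)OB(OC(C)C)OC(C)C; water, O
Why: Bromine–lithium exchange at −78 °C, borate trapping and mild hydrolysis give the arylboronic acid, the MOM ether and the terminal alkene being inert to these conditions.

Step 10
Reactants: 22 2,4,6-trihydroxyacetophenone
Product: 23 1-[2,4,6-trihydroxy-3-(3-methylbut-2-en-1-yl)phenyl]ethan-1-one
Conditions: prenyl bromide, DBU, THF, 0 °C to rt
Reagents that add atoms: prenyl bromide (1-bromo-3-methylbut-2-ene), CC(C)=CCBr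
Why: C-alkylation of the ambident phloroacetophenone anion gives a single mono-C-prenyl isomer because the two free ring positions are equivalent, with O-prenyl and doubly prenylated material removed by chromatography.

Step 11
Reactants: 23 1-[2,4,6-trihydroxy-3-(3-methylbut-2-en-1-yl)phenyl]ethan-1-one
Product: 24 1-[2-hydroxy-4,6-bis(methoxymethoxy)-3-(3-methylbut-2-en-1-yl)phenyl]ethan-1-one
Conditions: MOMCl (2.2 equiv), i-Pr2NEt, CH2Cl2, 0 °C to rt
Reagents that add atoms: chloromethyl methyl ether, COCCl
Why: Selective etherification should take the para hydroxyl and the less hindered ortho hydroxyl and leave free the chelated hydroxyl flanked by acetyl and prenyl, which fixes the later pyranone closure on the oxygen next to the prenyl group; the regiochemistry is to be confirmed by NOE before going on.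

Step 12
Reactants: 24 1-[2-hydroxy-4,6-bis(methoxymethoxy)-3-(3-methylbut-2-en-1-yl)phenyl]ethan-1-one
Product: 26 5,7-bis(methoxymethoxy)-8-(3-methylbut-2-en-1-yl)-4H-chromen-4-one, via enaminone 25 (not isolated)
Conditions: Me2NCH(OMe)2, toluene, 90 °C; then AcOH, CH2Cl2, 40 °C
Reagents that add atoms: N,N-dimethylformamide dimethyl acetal, COC(OC)N(C)C
Why: Enaminone formation followed by intramolecular oxa-Michael addition and loss of dimethylamine closes ring C on the only free phenol, and acetic acid is too weak to cleave the aryl MOM ethers.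

Step 13
Reactants: 26 5,7-bis(methoxymethoxy)-8-(3-methylbut-2-en-1-yl)-4H-chromen-4-one; 21 [2-methoxy-4-(methoxymethoxy)-5-(2-methylbut-3-en-2-yl)phenyl]boronic acid
Product: 27 (2S)-2-[2-methoxy-4-(methoxymethoxy)-5-(2-methylbut-3-en-2-yl)phenyl]-5,7-bis(methoxymethoxy)-8-(3-methylbut-2-en-1-yl)-2,3-dihydro-4H-chromen-4-one
Conditions: 21 (2 equiv), [RhCl(C2H4)2]2 (3 mol %), (1S,4S)-2,5-diphenylbicyclo[2.2.2]octa-2,5-diene (7 mol %), aq. KOH (0.5 equiv), 1,4-dioxane/H2O, 40 °C
Reagents that add atoms: none
Why: Hayashi–Miyaura asymmetric 1,4-addition: transmetalation gives an aryl complex of monovalent rhodium held by the chiral diene, which inserts the chromone C2=C3 bond on the Re face of C2 (O1 > C3 > H) to set 2S under ligand control, and hydrolysis of the rhodium enolate releases the flavanone.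

Step 14
Reactants: 27 (2S)-tris-MOM flavanone
Product: 28 (2S)-5,7-dihydroxy-2-[4-hydroxy-2-methoxy-5-(2-methylbut-3-en-2-yl)phenyl]-8-(3-methylbut-2-en-1-yl)-2,3-dihydro-4H-chromen-4-one (target)
Conditions: 3 M aq. HCl, MeOH/THF, 40 °C, short reaction time
Reagents that add atoms: none
Why: Acid-catalysed acetal exchange with methanol removes the three aryl MOM ethers, and the absence of base together with low temperature and short time should keep C2 from opening to the chalcone and leave the prenyl and 1,1-dimethylallyl groups uncyclised.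

**Compound list**
1 | prenyl chloride (1-chloro-3-methylbut-2-ene) | CC(C)=CCCl | starting material
2 | prenylmagnesium chloride | CC(C)=CC[Mg]Cl | intermediate (not isolated)
3 | 2,2-dimethylbut-3-en-1-ol | C=CC(C)(C)CO | intermediate
4 | 2,2-dimethylbut-3-enal | C=CC(C)(C)C=O | intermediate
5 | dimethyl (2-oxopropyl)phosphonate | COP(=O)(CC(C)=O)OC | starting material
6 | (E)-5,5-dimethylhepta-3,6-dien-2-one | C=CC(C)(C)/C=C/C(C)=O | intermediate
7 | (E)-1,1,1-trifluoro-7,7-dimethylnona-5,8-diene-2,4-dione | C=CC(C)(C)/C=C/C(=O)CC(=O)C(F)(F)F | intermediate (not isolated)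
8 | (E)-1-diazo-5,5-dimethylhepta-3,6-dien-2-one | C=CC(C)(C)/C=C/C(=O)C=[N+]=[N-] | intermediate
9 | chloroacetaldehyde dimethyl acetal (2-chloro-1,1-dimethoxyethane) | COC(CCl)OC | starting material
10 | sodium methoxyacetylide | [Na+].[C-]#COC | intermediate (not isolated)
11 | methoxyacetylene | COC#C | intermediate
12 | (E)-5,5-dimethylhepta-1,3,6-trien-1-one (vinylketene) | C=CC(C)(C)/C=C/C=C=O | intermediate (not isolated)
13 | 3-methoxy-4-[(1E)-3,3-dimethylpenta-1,4-dien-1-yl]cyclobut-2-en-1-one (racemic) | C=CC(C)(C)/C=C/C1C(OC)=CC1=O | intermediate (not isolated)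
14 | (3E,5E)-3-methoxy-7,7-dimethylnona-1,3,5,8-tetraen-1-one (dienylketene) | O=C=C/C(OC)=C\C=C\C(C)(C)C=C | intermediate (not isolated)
15 | 3-methoxy-6-(2-methylbut-3-en-2-yl)cyclohexa-2,4-dien-1-one (racemic) | C=CC(C)(C)C1C=CC(OC)=CC1=O | intermediate (not isolated)
16 | 5-methoxy-2-(2-methylbut-3-en-2-yl)phenol | C=CC(C)(C)c1ccc(OC)cc1O | intermediate
17 | 4-methoxy-2-(methoxymethoxy)-1-(2-methylbut-3-en-2-yl)benzene | C=CC(C)(C)c1ccc(OC)cc1OCOC | intermediate
18 | 1-bromo-2-methoxy-4-(methoxymethoxy)-5-(2-methylbut-3-en-2-yl)benzene | C=CC(C)(C)c1cc(Br)c(OC)cc1OCOC | intermediate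
19 | [2-methoxy-4-(methoxymethoxy)-5-(2-methylbut-3-en-2-yl)phenyl]lithium | [Li]c1cc(C(C)(C)C=C)c(OCOC)cc1OC | intermediate (not isolated)
20 | lithium [2-methoxy-4-(methoxymethoxy)-5-(2-methylbut-3-en-2-yl)phenyl]triisopropoxyborate | [Li+].CC(C)O[B-](OC(C)C)(OC(C)C)c1cc(C(C)(C)C=C)c(OCOC)cc1OC | intermediate (not isolated)
21 | [2-methoxy-4-(methoxymethoxy)-5-(2-methylbut-3-en-2-yl)phenyl]boronic acid | C=CC(C)(C)c1cc(B(O)O)c(OC)cc1OCOC | intermediate
22 | 2,4,6-trihydroxyacetophenone | CC(=O)c1c(O)cc(O)cc1O | starting material
23 | 1-[2,4,6-trihydroxy-3-(3-methylbut-2-en-1-yl)phenyl]ethan-1-one | CC(=O)c1c(O)cc(O)c(CC=C(C)C)c1O | intermediate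
24 | 1-[2-hydroxy-4,6-bis(methoxymethoxy)-3-(3-methylbut-2-en-1-yl)phenyl]ethan-1-one | CC(=O)c1c(OCOC)cc(OCOC)c(CC=C(C)C)c1O | intermediate
25 | (E)-3-(dimethylamino)-1-[2-hydroxy-4,6-bis(methoxymethoxy)-3-(3-methylbut-2-en-1-yl)phenyl]prop-2-en-1-one | CN(C)/C=C/C(=O)c1c(OCOC)cc(OCOC)c(CC=C(C)C)c1O | intermediate (not isolated)
26 | 5,7-bis(methoxymethoxy)-8-(3-methylbut-2-en-1-yl)-4H-chromen-4-one | O=c1ccoc2c(CC=C(C)C)c(OCOC)cc(OCOC)c12 | intermediate
27 | (2S)-2-[2-methoxy-4-(methoxymethoxy)-5-(2-methylbut-3-en-2-yl)phenyl]-5,7-bis(methoxymethoxy)-8-(3-methylbut-2-en-1-yl)-2,3-dihydro-4H-chromen-4-one | C=CC(C)(C)c1cc([C@@H]2CC(=O)c3c(OCOC)cc(OCOC)c(CC=C(C)C)c3O2)c(OC)cc1OCOC | intermediate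
28 | (2S)-5,7-dihydroxy-2-[4-hydroxy-2-methoxy-5-(2-methylbut-3-en-2-yl)phenyl]-8-(3-methylbut-2-en-1-yl)-2,3-dihydro-4H-chromen-4-one | C=CC(C)(C)c1cc([C@@H]2CC(=O)c3c(O)cc(O)c(CC=C(C)C)c3O2)c(OC)cc1O | target

**Totals**
Total step count: 14. Longest linear sequence: 10 steps (steps 1, 2, 3, 4, 6, 7, 8, 9, 13, 14).

**Steps most likely to fail**

Step 6 (benzannulation). The volatile ynol ether may escape or polymerise before it traps the ketene, the ketene may dimerise, and the 3,3-dimethyl-1,4-diene may undergo a light-induced di-π-methane rearrangement. Fallback: ring B is bought and the quaternary carbon is made by an aromatic Claisen rearrangement. The fallback sets out from prenyl chloride 1, which alkylates commercial 3-methoxyphenol (COc1cccc(O)c1; K2CO3, acetone, reflux) to give 1-methoxy-3-[(3-methylbut-2-en-1-yl)oxy]benzene F1. Heating F1 in N,N-diethylaniline at about 190 °C should transfer the allyl unit with inversion to the ring carbon ortho to oxygen and para to OMe. After separation from the isomer formed at the carbon between the two oxygens, this gives phenol 16, where the route is rejoined.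

Step 13 (asymmetric 1,4-addition). The electron-rich ortho-methoxy boronic acid may protodeboronate faster than it transmetalates, insertion into the 5,7,8-trisubstituted chromone may be slow, and facial selectivity may be poor. Arene 17 returned by protodeboronation can be re-brominated in step 8. Fallback: the flavanone is made by the chalcone route and resolved. The fallback sets out from bromide 18: bromine–lithium exchange (n-BuLi, THF, −78 °C) and quench with DMF give 2-methoxy-4-(methoxymethoxy)-5-(2-methylbut-3-en-2-yl)benzaldehyde F2. Claisen–Schmidt condensation of F2 with ketone 24 (KOH, EtOH, rt) gives the (E)-2'-hydroxychalcone F3. Cyclisation of F3 by intramolecular oxa-Michael addition (NaOAc, EtOH, reflux) gives the racemic tris-MOM flavanone F4. Preparative HPLC on a chiral polysaccharide phase then delivers the (2S)-enantiomer, which is compound 27, where the route is rejoined; the other antipode can be reopened to F3 with base and recycled.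

Step 14 (global deprotection). Acid may promote ring opening and re-closure at C2 with erosion of the configuration, or cyclisation of the prenyl or 1,1-dimethylallyl groups onto the neighbouring phenols. Fallback: the acetals are exchanged for silyl ethers without Brønsted acid and the silyl ethers are then cleaved under buffered conditions. The fallback sets out from 27: Et3SiOTf and 2,2'-bipyridyl (CH2Cl2, 0 °C) should convert the three aryl MOM ethers into the tris(triethylsilyl) ether F5. HF·pyridine in THF/pyridine at 0 °C then removes the silyl groups to give target 28.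

**Further compounds**
F1 | step 6 | 1-methoxy-3-[(3-methylbut-2-en-1-yl)oxy]benzene | COc1cccc(OCC=C(C)C)c1
F2 | step 13 | 2-methoxy-4-(methoxymethoxy)-5-(2-methylbut-3-en-2-yl)benzaldehyde | C=CC(C)(C)c1cc(C=O)c(OC)cc1OCOC
F3 | step 13 | (E)-1-[2-hydroxy-4,6-bis(methoxymethoxy)-3-(3-methylbut-2-en-1-yl)phenyl]-3-[2-methoxy-4-(methoxymethoxy)-5-(2-methylbut-3-en-2-yl)phenyl]prop-2-en-1-one | C=CC(C)(C)c1cc(/C=C/C(=O)c2c(OCOC)cc(OCOC)c(CC=C(C)C)c2O)c(OC)cc1OCOC
F4 | step 13 | racemic 2-[2-methoxy-4-(methoxymethoxy)-5-(2-methylbut-3-en-2-yl)phenyl]-5,7-bis(methoxymethoxy)-8-(3-methylbut-2-en-1-yl)-2,3-dihydro-4H-chromen-4-one | C=CC(C)(C)c1cc(C2CC(=O)c3c(OCOC)cc(OCOC)c(CC=C(C)C)c3O2)c(OC)cc1OCOC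
F5 | step 14 | (2S)-2-[2-methoxy-5-(2-methylbut-3-en-2-yl)-4-(triethylsilyloxy)phenyl]-8-(3-methylbut-2-en-1-yl)-5,7-bis(triethylsilyloxy)-2,3-dihydro-4H-chromen-4-one | C=CC(C)(C)c1cc([C@@H]2CC(=O)c3c(O[Si](CC)(CC)CC)cc(O[Si](CC)(CC)CC)c(CC=C(C)C)c3O2)c(OC)cc1O[Si](CC)(CC)CC
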